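The 31-membered lactone ring (C1 carbonyl, C2–C29 methylenes, C30 OCH2, ring oxygen) carries one functional group, so it is opened in the unfunctionalised polymethylene arc at C14–C15. The key step makes this bond by ring-closing olefin metathesis of an acyclic diene ester whose acyl arm (C1–C14) and alkoxy arm (C15–C30) each end in a vinyl group, and saturates the new C14=C15 alkene in the same pot. It exploits the remoteness of C14 and C15 from the C1 ester (12 and 15 methylenes away): both arms end in the same pentenyl unit, so one twofold copper-catalysed coupling of a dibromo ester with a single Grignard reagent builds the precursor.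

Key step: step 3

Assumption: pent-4-en-1-ylmagnesium bromide (4) is taken as a purchasable THF solution; atom numbers follow the lactone chain from the carbonyl carbon C1 to the OCH2 carbon C30.

Step 1
Reactants: 1 10-bromodecanoic acid; 2 12-bromododecan-1-ol
Product: 3 12-bromododecyl 10-bromodecanoate
Conditions: p-TsOH·H2O (5 mol %), toluene, reflux, Dean–Stark trap
Reagents that add atoms: none
Why: Fischer esterification, driven to completion by azeotropic removal of water; the primary bromides should be inert to catalytic sulfonic acid in toluene and no stereocentre is formed.

Step 2
Reactants: 3 12-bromododecyl 10-bromodecanoate; 4 pent-4-en-1-ylmagnesium bromide (2.4 equiv)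
Product: 5 heptadec-16-en-1-yl pentadec-14-enoate
Conditions: Li2CuCl4 (5 mol %), NMP (4 equiv), THF, slow addition of 4, 0 °C to rt
Reagents that add atoms: none
Why: Twofold copper-catalysed alkyl–alkyl Kumada-type cross-coupling (Kochi coupling): the organocopper species generated from 4 and catalytic Li2CuCl4 should displace both primary bromides far faster than 4 adds to the ester carbonyl when 4 is added slowly in the presence of NMP, and no stereocentre is formed.

Step 3
Reactants: 5 heptadec-16-en-1-yl pentadec-14-enoate
Product: 7 oxacyclohentriacontan-2-one (triacontan-30-olide), via oxacyclohentriacont-15-en-2-one 6 (not isolated)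
Conditions: second-generation Grubbs catalyst RuCl2(=CHPh)(H2IMes)(PCy3) (5 mol %), 1,4-benzoquinone (10 mol %), CH2Cl2 (1 mM, slow addition of 5), 40 °C, argon sparge; then concentrate, EtOAc, Pd/C (10 wt % Pd), H2 (1 atm), rt
Reagents that add atoms: none
Why: Ring-closing olefin metathesis by the Chauvin mechanism: the ruthenium benzylidene exchanges onto one terminal vinyl group of 5, the resulting alkylidene adds across the other vinyl group through a ruthenacyclobutane, and cycloreversion joins C14 to C15 as a double bond with loss of ethylene, after which palladium-catalysed syn addition of H2 converts C14=C15 into the C14–C15 single bond. The closest known reaction type is the macrocyclic ring-closing metathesis of ω-alkenyl ω-alkenoates followed by hydrogenation, as used for saturated musk-type macrolides. The 31-membered oxacycle is closed in the endo mode of ring-closing metathesis (both olefinic carbons become ring atoms), the ring being strain-free and the closure driven by removal of ethylene. No stereocentre is formed, and the E/Z geometry at C14=C15 is irrelevant because both isomers converge on hydrogenation. The step needs cyclisation to win over acyclic diene metathesis oligomerisation and needs the double bonds to stay at the chain ends: the first is secured by 1 mM pseudo-dilution and the reversibility of metathesis (oligomers can back-bite to the unstrained macrocycle), the second by 1,4-benzoquinone, which intercepts ruthenium hydrides, and by the mild temperature. The ester lies 12 and 15 methylene groups from the reacting carbons, so it should neither chelate the ruthenium alkylidene nor react with H2 over Pd/C.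

Compound list
1 | 10-bromodecanoic acid | OC(=O)CCCCCCCCCBr | starting material
2 | 12-bromododecan-1-ol | OCCCCCCCCCCCCBr | starting material
3 | 12-bromododecyl 10-bromodecanoate | BrCCCCCCCCCC(=O)OCCCCCCCCCCCCBr | intermediate
4 | pent-4-en-1-ylmagnesium bromide | C=CCCC[Mg]Br | starting material
5 | heptadec-16-en-1-yl pentadec-14-enoate | C=CCCCCCCCCCCCCC(=O)OCCCCCCCCCCCCCCCC=C | intermediate
6 | oxacyclohentriacont-15-en-2-one (E/Z mixture, not isolated; geometry left open because both isomers converge) | O=C1CCCCCCCCCCCCC=CCCCCCCCCCCCCCCCO1 | intermediate
7 | oxacyclohentriacontan-2-one (triacontan-30-olide) | O=C1CCCCCCCCCCCCCCCCCCCCCCCCCCCCCO1 | target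

Total step count: 3
Longest linear sequence: 3 steps (1 → 2 → 3)

Steps most likely to fail

1. Step 3 (key step). What may go wrong: acyclic diene metathesis oligomerisation competing with ring closure, and ruthenium-hydride-mediated migration of the terminal double bonds before closure, which would shorten the ring by one or more methylene units. The fallback still closes the ring at C14–C15, by ring-closing alkyne metathesis. Setting out from 3, twofold Li2CuCl4-catalysed coupling (THF, NMP, 0 °C) with hex-4-yn-1-ylmagnesium chloride F1, made from commercial 6-chlorohex-2-yne and magnesium turnings in THF, should give octadec-16-yn-1-yl hexadec-14-ynoate F2. The molybdenum alkylidyne complex Mo(≡CC6H4OMe-4)(OSiPh3)3 with 5 Å molecular sieves in toluene at high dilution should then close oxacyclohentriacont-15-yn-2-one F3 with loss of but-2-yne; this catalyst class does not migrate triple bonds. Hydrogenation of F3 over Pd/C (H2, EtOAc, rt) comes back to the route at 7.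

2. Step 2. What may go wrong: addition of the Grignard reagent to the ester carbonyl competing with substitution at the two bromides, which would cleave the ester linkage. The fallback performs the couplings before the ester exists. Setting out from 1, 2 and 4, the bromo acid 1 is coupled with 4 (one extra equivalent to form the magnesium carboxylate, Li2CuCl4 cat., THF, −20 °C) to give pentadec-14-enoic acid F4. The bromo alcohol 2 is coupled in the same way, as its bromomagnesium alkoxide, to give heptadec-16-en-1-ol F5. Steglich esterification of F4 with F5 (N,N'-diisopropylcarbodiimide, DMAP cat., CH2Cl2, rt) comes back to the route at 5.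

3. Step 1. What may go wrong: incomplete equilibrium esterification, and acid-promoted etherification or loss of halide at the bromomethylene termini during prolonged reflux. The fallback uses irreversible acylation. Setting out from 1, oxalyl chloride with catalytic DMF in CH2Cl2 should give 10-bromodecanoyl chloride F6, which acylates 2 in CH2Cl2 with pyridine at 0 °C and comes back to the route at 3.

Further compounds
F1 | step 3 | hex-4-yn-1-ylmagnesium chloride | CC#CCCC[Mg]Cl
F2 | step 3 | octadec-16-yn-1-yl hexadec-14-ynoate | CC#CCCCCCCCCCCCCC(=O)OCCCCCCCCCCCCCCCC#CC
F3 | step 3 | oxacyclohentriacont-15-yn-2-one | O=C1CCCCCCCCCCCCC#CCCCCCCCCCCCCCCCO1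
F4 | step 2 | pentadec-14-enoic acid | C=CCCCCCCCCCCCCC(=O)O
F5 | step 2 | heptadec-16-en-1-ol | C=CCCCCCCCCCCCCCCCO
F6 | step 1 | 10-bromodecanoyl chloride | ClC(=O)CCCCCCCCCBr
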